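The pitfall in these runs is to read percent of charge as speed. At 30.0 h the west run shows less product than the north run, 9 % against 16 %, yet in concentration it holds more, 34.2 mM against 15.2 mM. Each flask is stirred under held gas while starting material is fed in over 25 h.

the same everywhere: gas 6.1 mM (held)
- north: starting material 0.095 M (fed, over 25 h); run made earlier
- west: starting material 0.38 M (fed, over 25 h); run made earlier
- flask: starting material 0.19 M (fed, over 25 h); time 30 h

| run | time / h | product / % | starting material / % |
|---|---|---|---|
| north | 2.50 | 0 | 8 |
| north | 4.00 | 0 | 11 |
| north | 6.00 | 0 | 22 |
| north | 8.00 | 0 | 26 |
| north | 12.0 | 2 | 37 |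
| north | 20.0 | 6 | 54 |
| north | 30.0 | 16 | 54 |
| west | 4.00 | 1 | 14 |
| west | 8.00 | 1 | 29 |
| west | 12.0 | 2 | 39 |
| west | 15.0 | 2 | 51 |
| west | 20.0 | 3 | 68 |
| west | 25.0 | 8 | 81 |
| west | 30.0 | 9 | 79 |

(readings scatter by 1.5 percentage points)

- amount of product in percent of the starting material charged, at 3.0 h, 10 h, 20 h and 30 h

- at the start none of the gas is in solution
- percentages count the whole charge, also what has not yet gone in

I start from two extreme versions of the flask, both anchored on the north run at 30 h. If product concentration rose in step with the charge, percent would not change with charge, and the flask would show 16 %. If product concentration ignored the charge, the flask would show 8.00 %.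

One number places the real flask between these. The two runs give 0.585 for n, the exponent by which product concentration at 30 h grows with the charge, an apparent order in the charge, with dosing time and gas held as they stand in both runs. It is a reading, carrying the scatter of 1.5 percentage points on each percentage. Since n lies between 0 and 1, percent falls as the charge to the power n minus 1, and my reckoning for the flask at 30 h is 12.0 %.

The forecast gives 0.1 %, 1.1 %, 5.2 % and 12.5 %, reasoning that “an intermediate builds up”. Its last value stands a little above mine.

The flask gives 0.0334 %, 1.11 %, 5.78 % and 13.7 %, so the forecast is right within the margin.

    starting material + partner ⇌ adduct (K = 360 /M, k = 0.220 /M/min)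
    adduct → product (k = 7.40 × 10⁻⁴ /min)
    gas ⇌ partner, rate k3*(csat - [partner]) (kL = 0.0120 /min)
    partner → decomposed reagent (k = 2.50 × 10⁻⁴ /min)

My 12.0 % lies 1.7 points below the flask's value at 30 h. From that value, n puts a flask with twice the starting material at 10.3 %, and that run gives 9.42 %. In the flask at 30.0 h, starting material, partner and adduct relax towards each other by their reversible step alone with a half-life of 0.405 h, both ways together, against 15.6 h for adduct going on to product. At that time the flask holds adduct at 20.7 % beside product at 13.7 %.

Readings and results come from a simulation for an exercise.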